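**Retrosynthetic overview**

1. Hypholomine B is a 2,3-dihydro-4H-furo[3,2-c]pyran-4-one (ring A = fused 2-pyranone, ring B = dihydrofuran; O1, C2, C3, C3a, C4(=O), O5, C6, C7, C7a) with a catechol on C2, a 4-hydroxy-2-pyranon-6-yl group (ring C) on C3 and a styryl arm on C6. Last operations: desilylation, and closure of ring C from a C3 carboxylic acid through a 3,5-diketo ester.
2. Key disconnection: ring B is cut at O1–C2 and C3–C3a. This is an oxidative radical [3+2] annulation of a 4-hydroxy-2-pyranone (ring A) with an (E)-caffeoyl imide of Oppolzer's sultam, which sets C2 and C3 (2S,3S, trans).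
3. Enabling feature: O1–C7a=C3a is the enol (4-OH/C-3) of a cyclic 1,3-dicarbonyl, which Mn(III) oxidises to an electrophilic C-3 radical. C3–C2 is a β-aryl acryloyl unit: the catechol ring on C2 stabilises the benzylic radical and cation, and the carbonyl on C3 (later C-6' of ring C) carries the removable chiral controller.
4. The styryl arm of ring A is carried through the key step as a 2-silyloxy-2-arylethyl group (aldol adduct of the triacetic acid lactone dianion), because a free styrylpyranone alkene would itself be a radical acceptor. It is unveiled by acid elimination right after the key step.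
5. Ring order: ring A is bought (triacetic acid lactone), ring B is formed in step 6, ring C is closed in step 10.

Key step: step 6

Assumption: N-enoyl derivatives of (2R)-bornane-10,2-sultam are attacked at Cα on the re face (s-cis enoyl, C=O anti to SO2), so the (2S)-sultam is used to obtain 2S,3S. If the sense proves opposite, the equally available (2R)-sultam replaces it with no other change.

**Route**

Step 1
Reactants: 1 caffeic acid [(E)-3-(3,4-dihydroxyphenyl)prop-2-enoic acid]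
Product: 3 (E)-3-[3,4-bis(triisopropylsilyloxy)phenyl]prop-2-enoic acid, via silyl ester 2 (not isolated)
Conditions: TIPSCl (3.3 equiv), imidazole, DMF, rt; then THF–H2O–AcOH, rt
Reagents that add atoms: triisopropylsilyl chloride, CC(C)[Si](Cl)(C(C)C)C(C)C
Why: Silyl ether protection (TIPSCl/imidazole) of both phenols and the acid, then selective hydrolysis of the much more labile silyl ester, should give a catechol protection that is stable to Mn(III)/AcOH, LiOOH and DBU and is removed by fluoride.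

Step 2
Reactants: 3 (E)-3-[3,4-bis(triisopropylsilyloxy)phenyl]prop-2-enoic acid; 4 (2S)-bornane-10,2-sultam [(1R)-(+)-2,10-camphorsultam]
Product: 6 N-[(E)-3-[3,4-bis(triisopropylsilyloxy)phenyl]prop-2-enoyl]-(2S)-bornane-10,2-sultam, via acid chloride 5 (not isolated)
Conditions: 1-chloro-N,N,2-trimethylprop-1-en-1-amine (Ghosez reagent), CH2Cl2, 0 °C; then 4, NaH, THF, 0 °C to rt
Reagents that add atoms: none
Why: N-Acylation of the sodium salt of the sultam by an acid chloride made under neutral conditions should install the chiral controller without touching the E-alkene or the silyl ethers.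

Step 3
Reactants: 7 3,4-dihydroxybenzaldehyde
Product: 8 3,4-bis(triisopropylsilyloxy)benzaldehyde
Conditions: TIPSCl (2.4 equiv), imidazole, DMF, rt
Reagents that add atoms: triisopropylsilyl chloride, CC(C)[Si](Cl)(C(C)C)C(C)C
Why: Silyl ether formation on the catechol should give the aldehyde in the same protected form as the acceptor.

Step 4
Reactants: 9 4-hydroxy-6-methyl-2H-pyran-2-one (triacetic acid lactone); 8 3,4-bis(triisopropylsilyloxy)benzaldehyde
Product: 11 6-[2-hydroxy-2-[3,4-bis(triisopropylsilyloxy)phenyl]ethyl]-4-hydroxy-2H-pyran-2-one (racemic), via dilithio dianion 10 (not isolated)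
Conditions: LDA (2.2 equiv), THF, −78 °C; then 8, −78 °C; AcOH quench
Reagents that add atoms: none
Why: Dianion aldol addition: the second deprotonation of the lactone occurs at the 6-methyl group and this vinylogous carbanion should add to the aldehyde at that carbon; the carbinol centre forms as a racemate and is destroyed in step 7.

Step 5
Reactants: 11 6-[2-hydroxy-2-[3,4-bis(triisopropylsilyloxy)phenyl]ethyl]-4-hydroxy-2H-pyran-2-one
Product: 13 6-[2-(tert-butyldimethylsilyloxy)-2-[3,4-bis(triisopropylsilyloxy)phenyl]ethyl]-4-hydroxy-2H-pyran-2-one (racemic), via bis-silyl ether 12 (not isolated)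
Conditions: TBSCl (2.5 equiv), imidazole, DMF, rt; then THF–H2O–AcOH, rt
Reagents that add atoms: tert-butyldimethylsilyl chloride, CC(C)(C)[Si](C)(C)Cl
Why: Silyl ether formation followed by hydrolysis of the 4-O-silyl group (a vinylogous silyl ester) should leave the secondary silyl ether, so that the future styrene is stored as a saturated arm that cannot accept radicals and the 4-OH/C-3 enol is free.

Step 6
Reactants: 13 6-[2-(tert-butyldimethylsilyloxy)-2-[3,4-bis(triisopropylsilyloxy)phenyl]ethyl]-4-hydroxy-2H-pyran-2-one; 6 N-[(E)-3-[3,4-bis(triisopropylsilyloxy)phenyl]prop-2-enoyl]-(2S)-bornane-10,2-sultam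
Product: 16 N-[(2S,3S)-2-[3,4-bis(triisopropylsilyloxy)phenyl]-6-[2-(tert-butyldimethylsilyloxy)-2-[3,4-bis(triisopropylsilyloxy)phenyl]ethyl]-4-oxo-2,3-dihydro-4H-furo[3,2-c]pyran-3-carbonyl]-(2S)-bornane-10,2-sultam (both epimers at the silyloxy carbon), via benzylic radical 14 (not isolated), via benzylic cation 15 (not isolated)
Conditions: Mn(OAc)3·2H2O (3 equiv), KOAc, degassed AcOH, 60 °C; 13 in excess (1.5 equiv)
Reagents that add atoms: none
Why: This is a Mn(III)-mediated oxidative radical [3+2] annulation of a cyclic 1,3-dicarbonyl with an alkene, closest to the known annulation of cyclic 1,3-diones with N-cinnamoyl bornane-10,2-sultams: the Mn(III) enolate of 13 gives an electrophilic C-3 radical that adds to the α-carbon of the enoyl imide (C3–C3a bond, radical 14), a second Mn(III) oxidises 14 to cation 15, and the 4-oxygen captures it (O1–C2 bond). Ring B closes in a 5-exo-trig mode by attack of the enol oxygen on the benzylic, quinone-methide-like carbon. C-3 is set in the radical addition by the sultam (s-cis enoyl, C=O anti to SO2, attack on the Cα si face remote from the sulfonyl oxygens and the camphor skeleton), and C-2 is set in the ring closure trans to the acyl group on C-3 under steric and thermodynamic control. Regioselectivity (C–C bond at the acyl-bearing carbon, C–O bond at the aryl-bearing carbon) is secured by the 3,4-bis(silyloxy)phenyl ring, which stabilises radical and cation at the benzylic carbon. Chemoselectivity rests on the absence of any other alkene and on closure through the 4-oxygen, which keeps the 2-pyranone (furo[3,2-c]pyran-4-one) rather than the 4-pyranone isomer; minor diastereomers should be removable by chromatography of the sultam adduct.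

Step 7
Reactants: 16 the annulation product of step 6
Product: 17 N-[(2S,3S)-2-[3,4-bis(triisopropylsilyloxy)phenyl]-6-[(E)-2-[3,4-bis(triisopropylsilyloxy)phenyl]ethenyl]-4-oxo-2,3-dihydro-4H-furo[3,2-c]pyran-3-carbonyl]-(2S)-bornane-10,2-sultam
Conditions: p-TsOH·H2O (0.2 equiv), toluene, 60 °C
Reagents that add atoms: none
Why: Acid-catalysed E1 elimination of silanol from the electron-rich benzylic silyl ether, driven by conjugation with ring A, should give the E-styryl arm; it is run with the auxiliary attached so that any erosion at C-2 or C-3 would appear as separable diastereomers.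

Step 8
Reactants: 17 the styryl imide of step 7
Product: 19 (2S,3S)-2-[3,4-bis(triisopropylsilyloxy)phenyl]-6-[(E)-2-[3,4-bis(triisopropylsilyloxy)phenyl]ethenyl]-4-oxo-2,3-dihydro-4H-furo[3,2-c]pyran-3-carboxylic acid, via peroxy acid 18 (not isolated)
Conditions: LiOH·H2O, 30% H2O2, THF–H2O 3:1, 0 °C; Na2SO3; then HCl to pH 3
Reagents that add atoms: hydrogen peroxide (as LiOOH), OO
Why: Peroxide-assisted hydrolysis of the N-acyl sultam: hydroperoxide should attack the exocyclic imide carbonyl faster than hydroxide opens the lactone or enolises C-3, releasing the acid with both stereocentres intact and returning the auxiliary.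

Step 9
Reactants: 19 the acid of step 8; 20 1-methoxy-1,3-bis(trimethylsilyloxy)buta-1,3-diene (Chan's diene)
Product: 23 methyl 5-[(2S,3S)-2-[3,4-bis(triisopropylsilyloxy)phenyl]-6-[(E)-2-[3,4-bis(triisopropylsilyloxy)phenyl]ethenyl]-4-oxo-2,3-dihydro-4H-furo[3,2-c]pyran-3-yl]-3,5-dioxopentanoate, via acid chloride 21 (not isolated), via silyl enol ether 22 (not isolated)
Conditions: Ghosez reagent, CH2Cl2, 0 °C; then 20 (2 equiv), CH2Cl2, −78 to 0 °C; 1 M HCl–THF work-up
Reagents that add atoms: none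
Why: Vinylogous Claisen-type γ-acylation of the bis-silyl dienol ether of methyl acetoacetate by the acid chloride is a neutral C-acylation that should avoid enolising C-3 next to the dihydrofuran oxygen, and gives the 3,5-diketo ester after hydrolysis of the silyl enol ether.

Step 10
Reactants: 23 the 3,5-diketo ester of step 9
Product: 24 4-hydroxy-6-[(2S,3S)-2-[3,4-bis(triisopropylsilyloxy)phenyl]-6-[(E)-2-[3,4-bis(triisopropylsilyloxy)phenyl]ethenyl]-4-oxo-2,3-dihydro-4H-furo[3,2-c]pyran-3-yl]-2H-pyran-2-one (tetra-O-TIPS hypholomine B)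
Conditions: DBU (2 equiv), toluene, rt; aq. citric acid work-up
Reagents that add atoms: none
Why: Base-mediated lactonisation of the 3,5-diketo ester (6-exo-trig attack of the δ-enolate oxygen on the ester, loss of methanol) should close ring C; the base is taken up by the acidic methylene groups of the diketo ester, which protects C-3 from enolisation.

Step 11
Reactants: 24 tetra-O-TIPS hypholomine B
Product: 25 hypholomine B
Conditions: HF·pyridine, pyridine, THF, 0 °C to rt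
Reagents that add atoms: none
Why: Fluoride-mediated cleavage of the four aryl silyl ethers under buffered, non-basic conditions should free both catechols without touching the styrene, the lactones or the C-2/C-3 stereocentres.

**Compound list**

1 | caffeic acid | OC(=O)/C=C/c1ccc(O)c(O)c1 | starting material
2 | triisopropylsilyl (E)-3-[3,4-bis(triisopropylsilyloxy)phenyl]prop-2-enoate | CC(C)[Si](C(C)C)(C(C)C)OC(=O)/C=C/c1ccc(O[Si](C(C)C)(C(C)C)C(C)C)c(O[Si](C(C)C)(C(C)C)C(C)C)c1 | intermediate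
3 | (E)-3-[3,4-bis(triisopropylsilyloxy)phenyl]prop-2-enoic acid | OC(=O)/C=C/c1ccc(O[Si](C(C)C)(C(C)C)C(C)C)c(O[Si](C(C)C)(C(C)C)C(C)C)c1 | intermediate
4 | (2S)-bornane-10,2-sultam | CC1(C)[C@H]2CC[C@@]13CS(=O)(=O)N[C@H]3C2 | starting material
5 | (E)-3-[3,4-bis(triisopropylsilyloxy)phenyl]prop-2-enoyl chloride | ClC(=O)/C=C/c1ccc(O[Si](C(C)C)(C(C)C)C(C)C)c(O[Si](C(C)C)(C(C)C)C(C)C)c1 | intermediate
6 | N-[(E)-3-[3,4-bis(triisopropylsilyloxy)phenyl]prop-2-enoyl]-(2S)-bornane-10,2-sultam | CC1(C)[C@H]2CC[C@@]13CS(=O)(=O)N(C(=O)/C=C/c4ccc(O[Si](C(C)C)(C(C)C)C(C)C)c(O[Si](C(C)C)(C(C)C)C(C)C)c4)[C@H]3C2 | intermediate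
7 | 3,4-dihydroxybenzaldehyde | O=Cc1ccc(O)c(O)c1 | starting material
8 | 3,4-bis(triisopropylsilyloxy)benzaldehyde | O=Cc1ccc(O[Si](C(C)C)(C(C)C)C(C)C)c(O[Si](C(C)C)(C(C)C)C(C)C)c1 | intermediate
9 | 4-hydroxy-6-methyl-2H-pyran-2-one (triacetic acid lactone) | Cc1cc(O)cc(=O)o1 | starting material
10 | dilithio dianion of 9 (lithium 6-(lithiomethyl)-2-oxo-2H-pyran-4-olate) | [Li+].[Li+].[CH2-]c1cc([O-])cc(=O)o1 | intermediate
11 | 6-[2-hydroxy-2-[3,4-bis(triisopropylsilyloxy)phenyl]ethyl]-4-hydroxy-2H-pyran-2-one (racemic) | O=c1cc(O)cc(CC(O)c2ccc(O[Si](C(C)C)(C(C)C)C(C)C)c(O[Si](C(C)C)(C(C)C)C(C)C)c2)o1 | intermediate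
12 | 4-(tert-butyldimethylsilyloxy)-6-[2-(tert-butyldimethylsilyloxy)-2-[3,4-bis(triisopropylsilyloxy)phenyl]ethyl]-2H-pyran-2-one | O=c1cc(O[Si](C)(C)C(C)(C)C)cc(CC(O[Si](C)(C)C(C)(C)C)c2ccc(O[Si](C(C)C)(C(C)C)C(C)C)c(O[Si](C(C)C)(C(C)C)C(C)C)c2)o1 | intermediate
13 | 6-[2-(tert-butyldimethylsilyloxy)-2-[3,4-bis(triisopropylsilyloxy)phenyl]ethyl]-4-hydroxy-2H-pyran-2-one (racemic) | O=c1cc(O)cc(CC(O[Si](C)(C)C(C)(C)C)c2ccc(O[Si](C(C)C)(C(C)C)C(C)C)c(O[Si](C(C)C)(C(C)C)C(C)C)c2)o1 | intermediate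
14 | benzylic radical formed by addition of the C-3 radical of 13 to the α-carbon of 6 | CC1(C)[C@H]2CC[C@@]13CS(=O)(=O)N(C(=O)[C@H]([CH]c4ccc(O[Si](C(C)C)(C(C)C)C(C)C)c(O[Si](C(C)C)(C(C)C)C(C)C)c4)c4c(O)cc(CC(O[Si](C)(C)C(C)(C)C)c5ccc(O[Si](C(C)C)(C(C)C)C(C)C)c(O[Si](C(C)C)(C(C)C)C(C)C)c5)oc4=O)[C@H]3C2 | intermediate
15 | benzylic cation formed by oxidation of 14 | CC1(C)[C@H]2CC[C@@]13CS(=O)(=O)N(C(=O)[C@H]([CH+]c4ccc(O[Si](C(C)C)(C(C)C)C(C)C)c(O[Si](C(C)C)(C(C)C)C(C)C)c4)c4c(O)cc(CC(O[Si](C)(C)C(C)(C)C)c5ccc(O[Si](C(C)C)(C(C)C)C(C)C)c(O[Si](C(C)C)(C(C)C)C(C)C)c5)oc4=O)[C@H]3C2 | intermediate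
16 | N-[(2S,3S)-2-[3,4-bis(triisopropylsilyloxy)phenyl]-6-[2-(tert-butyldimethylsilyloxy)-2-[3,4-bis(triisopropylsilyloxy)phenyl]ethyl]-4-oxo-2,3-dihydro-4H-furo[3,2-c]pyran-3-carbonyl]-(2S)-bornane-10,2-sultam (trans; both epimers at the silyloxy carbon) | CC1(C)[C@H]2CC[C@@]13CS(=O)(=O)N(C(=O)[C@H]4c5c(cc(CC(O[Si](C)(C)C(C)(C)C)c6ccc(O[Si](C(C)C)(C(C)C)C(C)C)c(O[Si](C(C)C)(C(C)C)C(C)C)c6)oc5=O)O[C@@H]4c4ccc(O[Si](C(C)C)(C(C)C)C(C)C)c(O[Si](C(C)C)(C(C)C)C(C)C)c4)[C@H]3C2 | intermediate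
17 | N-[(2S,3S)-2-[3,4-bis(triisopropylsilyloxy)phenyl]-6-[(E)-2-[3,4-bis(triisopropylsilyloxy)phenyl]ethenyl]-4-oxo-2,3-dihydro-4H-furo[3,2-c]pyran-3-carbonyl]-(2S)-bornane-10,2-sultam | CC1(C)[C@H]2CC[C@@]13CS(=O)(=O)N(C(=O)[C@H]4c5c(cc(/C=C/c6ccc(O[Si](C(C)C)(C(C)C)C(C)C)c(O[Si](C(C)C)(C(C)C)C(C)C)c6)oc5=O)O[C@@H]4c4ccc(O[Si](C(C)C)(C(C)C)C(C)C)c(O[Si](C(C)C)(C(C)C)C(C)C)c4)[C@H]3C2 | intermediate
18 | (2S,3S)-peroxy acid corresponding to 19 (formed as its lithium salt) | OOC(=O)[C@H]1c2c(cc(/C=C/c3ccc(O[Si](C(C)C)(C(C)C)C(C)C)c(O[Si](C(C)C)(C(C)C)C(C)C)c3)oc2=O)O[C@@H]1c1ccc(O[Si](C(C)C)(C(C)C)C(C)C)c(O[Si](C(C)C)(C(C)C)C(C)C)c1 | intermediate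
19 | (2S,3S)-2-[3,4-bis(triisopropylsilyloxy)phenyl]-6-[(E)-2-[3,4-bis(triisopropylsilyloxy)phenyl]ethenyl]-4-oxo-2,3-dihydro-4H-furo[3,2-c]pyran-3-carboxylic acid | OC(=O)[C@H]1c2c(cc(/C=C/c3ccc(O[Si](C(C)C)(C(C)C)C(C)C)c(O[Si](C(C)C)(C(C)C)C(C)C)c3)oc2=O)O[C@@H]1c1ccc(O[Si](C(C)C)(C(C)C)C(C)C)c(O[Si](C(C)C)(C(C)C)C(C)C)c1 | intermediate
20 | 1-methoxy-1,3-bis(trimethylsilyloxy)buta-1,3-diene | COC(O[Si](C)(C)C)=CC(=C)O[Si](C)(C)C | starting material
21 | acid chloride of 19 | ClC(=O)[C@H]1c2c(cc(/C=C/c3ccc(O[Si](C(C)C)(C(C)C)C(C)C)c(O[Si](C(C)C)(C(C)C)C(C)C)c3)oc2=O)O[C@@H]1c1ccc(O[Si](C(C)C)(C(C)C)C(C)C)c(O[Si](C(C)C)(C(C)C)C(C)C)c1 | intermediate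
22 | methyl 5-oxo-3-(trimethylsilyloxy)pent-2-enoate carrying the (2S,3S)-furopyranon-3-yl group at C-5 (silyl enol ether of 23) | COC(=O)C=C(O[Si](C)(C)C)CC(=O)[C@H]1c2c(cc(/C=C/c3ccc(O[Si](C(C)C)(C(C)C)C(C)C)c(O[Si](C(C)C)(C(C)C)C(C)C)c3)oc2=O)O[C@@H]1c1ccc(O[Si](C(C)C)(C(C)C)C(C)C)c(O[Si](C(C)C)(C(C)C)C(C)C)c1 | intermediate
23 | methyl 5-[(2S,3S)-2-[3,4-bis(triisopropylsilyloxy)phenyl]-6-[(E)-2-[3,4-bis(triisopropylsilyloxy)phenyl]ethenyl]-4-oxo-2,3-dihydro-4H-furo[3,2-c]pyran-3-yl]-3,5-dioxopentanoate | COC(=O)CC(=O)CC(=O)[C@H]1c2c(cc(/C=C/c3ccc(O[Si](C(C)C)(C(C)C)C(C)C)c(O[Si](C(C)C)(C(C)C)C(C)C)c3)oc2=O)O[C@@H]1c1ccc(O[Si](C(C)C)(C(C)C)C(C)C)c(O[Si](C(C)C)(C(C)C)C(C)C)c1 | intermediate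
24 | tetra-O-triisopropylsilyl hypholomine B | O=c1cc(O)cc([C@H]2c3c(cc(/C=C/c4ccc(O[Si](C(C)C)(C(C)C)C(C)C)c(O[Si](C(C)C)(C(C)C)C(C)C)c4)oc3=O)O[C@@H]2c2ccc(O[Si](C(C)C)(C(C)C)C(C)C)c(O[Si](C(C)C)(C(C)C)C(C)C)c2)o1 | intermediate
25 | hypholomine B, (2S,3S) | O=c1cc(O)cc([C@H]2c3c(cc(/C=C/c4ccc(O)c(O)c4)oc3=O)O[C@@H]2c2ccc(O)c(O)c2)o1 | target

**Step count and risks**

Total steps: 11. Longest linear sequence: 9 steps (7 → 8 → 11 → 13 → 16 → 17 → 19 → 23 → 24 → 25; steps 3–11). The acceptor branch (steps 1–2) joins at step 6.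

Steps most likely to fail:

Step 6. The pyranonyl radical may add too slowly to the deactivated enoyl imide, so that oxidative self-coupling or over-oxidation of 13, or acid-induced loss of the benzylic silyl ether, takes over; the auxiliary may also give insufficient face control. The fallback replaces the radical by a rhodium carbenoid, the imide by an electron-rich alkene at the aldehyde oxidation level, and auxiliary control by catalyst control. It sets out from 13 and 8. Diazo transfer to 13 (p-acetamidobenzenesulfonyl azide, Et3N, MeCN) would give 3-diazo-6-[2-(tert-butyldimethylsilyloxy)-2-[3,4-bis(triisopropylsilyloxy)phenyl]ethyl]-2H-pyran-2,4(3H)-dione F1. Wittig homologation of 8 with (1,3-dioxolan-2-ylmethyl)triphenylphosphonium bromide/t-BuOK and iodine-catalysed isomerisation would give 2-[(E)-2-[3,4-bis(triisopropylsilyloxy)phenyl]ethenyl]-1,3-dioxolane F2. Formal [3+2] cycloaddition of F1 with F2 under a chiral dirhodium carboxylate (Rh2(S-PTTL)4 or its enantiomer, CH2Cl2, rt) forms the same two bonds with loss of nitrogen and should give the trans (2S,3S)-3-(1,3-dioxolan-2-yl)-2,3-dihydro-4H-furo[3,2-c]pyran-4-one F3; face control here is less secure than with the sultam. TsOH·H2O in wet acetone would hydrolyse the acetal and eliminate silanol to give the (2S,3S)-6-styryl-4-oxo-2,3-dihydro-4H-furo[3,2-c]pyran-3-carbaldehyde F4. Pinnick oxidation (NaClO2, NaH2PO4, 2-methyl-2-butene) would give acid 19, where the route is rejoined; steps 7 and 8 are bypassed.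

Step 9. The hindered, α-branched acid chloride may be captured too slowly by the neutral dienol ether, so that ketene formation (epimerisation at C-3) or chloride-induced opening of the dihydrofuran competes. The fallback uses an anionic vinylogous Claisen acylation and a thermal acylketene ring closure, and sets out from 19. Carbonyldiimidazole would give the acyl imidazole F5. The lithium dienolate of 2,2,6-trimethyl-4H-1,3-dioxin-4-one (LiHMDS, THF, −78 °C) would be acylated by it to give the 6-(2-oxoalkyl)-2,2-dimethyl-4H-1,3-dioxin-4-one F6. Heating F6 in toluene (110 °C) would expel acetone and close the acylketene to the 4-hydroxy-2-pyranone, giving 24 directly; step 10 is bypassed.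

Step 8. Hydroperoxide or hydroxide may attack the 2-pyranone lactone of ring A or the aryl silyl ethers, or base may open the dihydrofuran by β-elimination from C-3, before the hindered imide is cleaved. The fallback is a non-hydrolytic removal of the auxiliary and sets out from 17. Titanium-mediated transesterification (Ti(OiPr)4, allyl alcohol, 70 °C) would give the allyl (2S,3S)-carboxylate F7 and return the sultam. Neutral deallylation (Pd(PPh3)4, morpholine, THF, rt) would give acid 19, where the route is rejoined.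

**Further compounds**

F1 | step 6 | 3-diazo-6-[2-(tert-butyldimethylsilyloxy)-2-[3,4-bis(triisopropylsilyloxy)phenyl]ethyl]-2H-pyran-2,4(3H)-dione | [N-]=[N+]=C1C(=O)OC(CC(O[Si](C)(C)C(C)(C)C)c2ccc(O[Si](C(C)C)(C(C)C)C(C)C)c(O[Si](C(C)C)(C(C)C)C(C)C)c2)=CC1=O
F2 | step 6 | 2-[(E)-2-[3,4-bis(triisopropylsilyloxy)phenyl]ethenyl]-1,3-dioxolane | C1(/C=C/c2ccc(O[Si](C(C)C)(C(C)C)C(C)C)c(O[Si](C(C)C)(C(C)C)C(C)C)c2)OCCO1
F3 | step 6 | (2S,3S)-2-[3,4-bis(triisopropylsilyloxy)phenyl]-6-[2-(tert-butyldimethylsilyloxy)-2-[3,4-bis(triisopropylsilyloxy)phenyl]ethyl]-3-(1,3-dioxolan-2-yl)-2,3-dihydro-4H-furo[3,2-c]pyran-4-one | O1CCOC1[C@H]1c2c(cc(CC(O[Si](C)(C)C(C)(C)C)c3ccc(O[Si](C(C)C)(C(C)C)C(C)C)c(O[Si](C(C)C)(C(C)C)C(C)C)c3)oc2=O)O[C@@H]1c1ccc(O[Si](C(C)C)(C(C)C)C(C)C)c(O[Si](C(C)C)(C(C)C)C(C)C)c1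
F4 | step 6 | (2S,3S)-2-[3,4-bis(triisopropylsilyloxy)phenyl]-6-[(E)-2-[3,4-bis(triisopropylsilyloxy)phenyl]ethenyl]-4-oxo-2,3-dihydro-4H-furo[3,2-c]pyran-3-carbaldehyde | O=C[C@H]1c2c(cc(/C=C/c3ccc(O[Si](C(C)C)(C(C)C)C(C)C)c(O[Si](C(C)C)(C(C)C)C(C)C)c3)oc2=O)O[C@@H]1c1ccc(O[Si](C(C)C)(C(C)C)C(C)C)c(O[Si](C(C)C)(C(C)C)C(C)C)c1
F5 | step 9 | acyl imidazole of acid 19 | O=C(n1ccnc1)[C@H]1c2c(cc(/C=C/c3ccc(O[Si](C(C)C)(C(C)C)C(C)C)c(O[Si](C(C)C)(C(C)C)C(C)C)c3)oc2=O)O[C@@H]1c1ccc(O[Si](C(C)C)(C(C)C)C(C)C)c(O[Si](C(C)C)(C(C)C)C(C)C)c1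
F6 | step 9 | 2,2-dimethyl-6-[2-oxo-2-[(2S,3S)-furopyranon-3-yl]ethyl]-4H-1,3-dioxin-4-one (furopyranonyl group as in 19) | CC1(C)OC(CC(=O)[C@H]2c3c(cc(/C=C/c4ccc(O[Si](C(C)C)(C(C)C)C(C)C)c(O[Si](C(C)C)(C(C)C)C(C)C)c4)oc3=O)O[C@@H]2c2ccc(O[Si](C(C)C)(C(C)C)C(C)C)c(O[Si](C(C)C)(C(C)C)C(C)C)c2)=CC(=O)O1
F7 | step 8 | allyl ester of acid 19 | C=CCOC(=O)[C@H]1c2c(cc(/C=C/c3ccc(O[Si](C(C)C)(C(C)C)C(C)C)c(O[Si](C(C)C)(C(C)C)C(C)C)c3)oc2=O)O[C@@H]1c1ccc(O[Si](C(C)C)(C(C)C)C(C)C)c(O[Si](C(C)C)(C(C)C)C(C)C)c1
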